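Ring C of the target is cut at O1–C2 and C3–C4. The feature exploited is that O1–C8a–C4a–C4 of ring C, fused to ring A, is the oxa-diene of an ortho-quinone methide, while C2 and C3 are the two carbons of an E-styrene. A chiral acid-catalysed hetero-Diels–Alder reaction between the quinone methide from a differentially protected salicyl alcohol and an E-styryl pinacolboronate closes ring C, forms both bonds and sets C2 and C3 as the trans pair in one operation. Boron at C3 is a hydroxyl placeholder that leaves the aryl group in control of the polarity. MOM ethers mark O7 and O3' for the galloyl esters; benzyl ethers cover the rest.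

Key step: step 7

Remark: 3,4,5-tris(benzyloxy)benzoic acid is taken as a catalogue compound (otherwise two routine steps from gallic acid), and in step 7 whichever enantiomer of the chiral acid delivers the drawn product is used.

Step 1
Reactants: 1 2,4,6-trihydroxybenzaldehyde
Product: 2 2,6-dihydroxy-4-(methoxymethoxy)benzaldehyde
Conditions: MOMCl (1.0 equiv), K2CO3, acetone, 0 °C → rt
Reagents that add atoms: chloromethyl methyl ether, COCCl
Why: Williamson-type O-alkylation (MOM protection), in which the 4-OH, para to the formyl group, is the most acidic hydroxyl and the only one never tied up in a hydrogen bond to the carbonyl, so one equivalent of reagent should alkylate it first.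

Step 2
Reactants: 2 2,6-dihydroxy-4-(methoxymethoxy)benzaldehyde
Product: 3 2-(benzyloxy)-6-hydroxy-4-(methoxymethoxy)benzaldehyde
Conditions: BnBr (1.05 equiv), K2CO3, DMF, rt
Reagents that add atoms: benzyl bromide, BrCc1ccccc1
Why: Williamson ether synthesis on two equivalent hydroxyls; after the first benzylation the remaining one is locked in a strong hydrogen bond to the formyl oxygen, which should stop the reaction at the mono-ether.

Step 3
Reactants: 3 2-(benzyloxy)-6-hydroxy-4-(methoxymethoxy)benzaldehyde
Product: 4 3-(benzyloxy)-2-(hydroxymethyl)-5-(methoxymethoxy)phenol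
Conditions: NaBH4, THF/MeOH, 0 °C; pH 7 work-up, used at once
Reagents that add atoms: none
Why: Borohydride reduction of the aldehyde to the primary alcohol leaves MOM and benzyl ethers untouched, and a cold neutral work-up with immediate use avoids premature ionisation of the electron-rich salicyl alcohol.

Step 4
Reactants: 5 3,4-dihydroxybenzaldehyde
Product: 6 4-(benzyloxy)-3-hydroxybenzaldehyde
Conditions: BnBr (1.0 equiv), NaHCO3, DMF, 40 °C
Reagents that add atoms: benzyl bromide, BrCc1ccccc1
Why: Regioselective Williamson etherification, since the weak base deprotonates only the more acidic 4-OH, which is conjugated with the para formyl group.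

Step 5
Reactants: 6 4-(benzyloxy)-3-hydroxybenzaldehyde
Product: 7 4-(benzyloxy)-3-(methoxymethoxy)benzaldehyde
Conditions: MOMCl, K2CO3, acetone, rt
Reagents that add atoms: chloromethyl methyl ether, COCCl
Why: MOM protection (Williamson-type O-alkylation) of the only remaining phenol, with the aldehyde and the benzyl ether inert.

Step 6
Reactants: 7 4-(benzyloxy)-3-(methoxymethoxy)benzaldehyde
Product: 8 2-[(E)-2-[4-(benzyloxy)-3-(methoxymethoxy)phenyl]ethenyl]-4,4,5,5-tetramethyl-1,3,2-dioxaborolane
Conditions: CH2(Bpin)2, LiTMP, THF, −78 °C → rt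
Reagents that add atoms: bis(4,4,5,5-tetramethyl-1,3,2-dioxaborolan-2-yl)methane, CC1(C)OB(CB2OC(C)(C)C(C)(C)O2)OC1(C)C
Why: Boron-Wittig olefination, in which the lithiated gem-diboronate adds to the non-enolisable aldehyde and syn-elimination of O–Bpin from the adduct should give the E-alkenylboronate, the geometry that later becomes the 2,3-trans relationship.

Step 7
Reactants: 4 3-(benzyloxy)-2-(hydroxymethyl)-5-(methoxymethoxy)phenol; 8 2-[(E)-2-[4-(benzyloxy)-3-(methoxymethoxy)phenyl]ethenyl]-4,4,5,5-tetramethyl-1,3,2-dioxaborolane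
Product: 10 (2S,3S)-5-(benzyloxy)-2-[4-(benzyloxy)-3-(methoxymethoxy)phenyl]-7-(methoxymethoxy)-3-(4,4,5,5-tetramethyl-1,3,2-dioxaborolan-2-yl)chromane, via ortho-quinone methide 9 (not isolated)
Conditions: TRIP (10 mol%, one enantiomer), 4 Å MS, PhMe, 0 °C → rt; 4 added slowly to 8 (2 equiv)
Reagents that add atoms: none
Why: Proposed new method: the acid ionises the benzylic C–OH bond of 4 (made labile by three oxygen donors on ring A) and the resulting quinone methide 9 stays hydrogen-bonded through its carbonyl oxygen to the chiral phosphate; the boron-bearing carbon of 8 then bonds to the exocyclic CH2 (C3–C4) while the benzylic carbon, whose positive charge is carried by the para-benzyloxyaryl group and the adjacent C–B bond, is captured by the quinone methide oxygen (O1–C2) in an asynchronous, suprafacial [4+2]. The closest known reaction type is the chiral Brønsted acid-catalysed inverse-electron-demand hetero-Diels–Alder reaction of in situ ortho-quinone methides with styrenes; a β-boryl styrene has not been used as the 2π partner. Ring C is closed as a dihydropyran by [4+2] cycloaddition onto the O1–C8a–C4a–C4 heterodiene, the second bond forming by six-membered capture of the benzylic cation inside the ion pair. The relative configuration at C2/C3 is controlled by the E geometry of 8, which suprafacial addition turns into the 2,3-trans (diequatorial) product, and the absolute configuration (2S,3S) by the catalyst pocket, which blocks one face of the planar heterodiene and thereby decides, through endo or exo placement of the aryl group, which alkene face is bonded. The step needs regioselectivity (aryl on C2, boron on C3), secured by the para-alkoxyaryl donor that outweighs the weak acceptor boron, and chemoselectivity for cycloaddition over styryl transfer from boron and over self-condensation of 9, secured by the hindered, weakly Lewis acidic pinacol ester and by slow addition of 4 to excess 8.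

Step 8
Reactants: 10 (2S,3S)-3-boryl chromane
Product: 11 (2R,3S)-5-(benzyloxy)-2-[4-(benzyloxy)-3-(methoxymethoxy)phenyl]-7-(methoxymethoxy)chroman-3-ol
Conditions: NaBO3·4H2O, THF/H2O, rt
Reagents that add atoms: sodium perborate, [Na+].[Na+].O[B-]1(O)OO[B-](O)(O)OO1
Why: Boronate oxidation by 1,2-migration of carbon from boron to oxygen proceeds with retention, so the C–B centre becomes the (3S) alcohol trans to the C2 aryl group (the C2 descriptor changes to R only through the priority rules), and the mildly basic medium should disfavour β-elimination of the ring oxygen.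

Step 9
Reactants: 11 (2R,3S)-chroman-3-ol
Product: 12 (2R,3S)-3,5-bis(benzyloxy)-2-[4-(benzyloxy)-3-(methoxymethoxy)phenyl]-7-(methoxymethoxy)chromane
Conditions: NaH, BnBr, DMF, 0 °C → rt
Reagents that add atoms: benzyl bromide, BrCc1ccccc1
Why: Williamson etherification of the secondary alkoxide keeps O3 out of the later acylation and touches neither stereocentre.

Step 10
Reactants: 12 (2R,3S)-3,5,4'-tri-O-benzyl-7,3'-di-O-MOM flavan
Product: 13 (2R,3S)-3,5-bis(benzyloxy)-2-[4-(benzyloxy)-3-hydroxyphenyl]chroman-7-ol
Conditions: 2 M HCl, MeOH/THF, 45 °C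
Reagents that add atoms: none
Why: Acid-catalysed acetal exchange with methanol removes both MOM groups and frees exactly the two phenols that are to be esterified, while benzyl ethers and the chroman ring should be stable to dilute acid at this temperature.

Step 11
Reactants: 13 (2R,3S)-3,5-bis(benzyloxy)-2-[4-(benzyloxy)-3-hydroxyphenyl]chroman-7-ol; 14 3,4,5-tris(benzyloxy)benzoic acid (2.4 equiv)
Product: 15 (2R,3S)-3,5-bis(benzyloxy)-2-[4-(benzyloxy)-3-[3,4,5-tris(benzyloxy)benzoyloxy]phenyl]chroman-7-yl 3,4,5-tris(benzyloxy)benzoate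
Conditions: DCC, DMAP (cat.), CH2Cl2, rt
Reagents that add atoms: none
Why: Steglich esterification acylates both phenols with the benzyl-protected gallic acid, and since no other free hydroxyl is present no selectivity is required.

Step 12
Reactants: 15 nona-O-benzyl bis-gallate
Product: 16 catechin 7,3'-di-O-gallate
Conditions: H2 (1 atm), Pd(OH)2/C, THF/EtOAc, rt
Reagents that add atoms: none
Why: Catalytic hydrogenolysis cleaves all nine benzyl ethers and leaves the aryl esters and both stereocentres intact, and a neutral aprotic medium with prompt work-up should limit migration of the 3'-galloyl group to the freed 4'-hydroxyl.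

Compound list
1 | 2,4,6-trihydroxybenzaldehyde | O=Cc1c(O)cc(O)cc1O | starting material
2 | 2,6-dihydroxy-4-(methoxymethoxy)benzaldehyde | O=Cc1c(O)cc(OCOC)cc1O | intermediate
3 | 2-(benzyloxy)-6-hydroxy-4-(methoxymethoxy)benzaldehyde | O=Cc1c(O)cc(OCOC)cc1OCc1ccccc1 | intermediate
4 | 3-(benzyloxy)-2-(hydroxymethyl)-5-(methoxymethoxy)phenol | COCOc1cc(O)c(CO)c(OCc2ccccc2)c1 | intermediate
5 | 3,4-dihydroxybenzaldehyde | O=Cc1ccc(O)c(O)c1 | starting material
6 | 4-(benzyloxy)-3-hydroxybenzaldehyde | O=Cc1ccc(OCc2ccccc2)c(O)c1 | intermediate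
7 | 4-(benzyloxy)-3-(methoxymethoxy)benzaldehyde | O=Cc1ccc(OCc2ccccc2)c(OCOC)c1 | intermediate
8 | 2-[(E)-2-[4-(benzyloxy)-3-(methoxymethoxy)phenyl]ethenyl]-4,4,5,5-tetramethyl-1,3,2-dioxaborolane | COCOc1cc(/C=C/B2OC(C)(C)C(C)(C)O2)ccc1OCc1ccccc1 | intermediate
9 | 5-(benzyloxy)-3-(methoxymethoxy)-6-methylidenecyclohexa-2,4-dien-1-one (ortho-quinone methide, not isolated) | C=C1C(=O)C=C(OCOC)C=C1OCc1ccccc1 | intermediate
10 | (2S,3S)-5-(benzyloxy)-2-[4-(benzyloxy)-3-(methoxymethoxy)phenyl]-7-(methoxymethoxy)-3-(4,4,5,5-tetramethyl-1,3,2-dioxaborolan-2-yl)chromane (2,3-trans) | COCOc1cc(OCc3ccccc3)c2c(c1)O[C@H](c1ccc(OCc3ccccc3)c(OCOC)c1)[C@@H](B1OC(C)(C)C(C)(C)O1)C2 | intermediate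
11 | (2R,3S)-5-(benzyloxy)-2-[4-(benzyloxy)-3-(methoxymethoxy)phenyl]-7-(methoxymethoxy)chroman-3-ol | COCOc1cc(OCc3ccccc3)c2c(c1)O[C@H](c1ccc(OCc3ccccc3)c(OCOC)c1)[C@@H](O)C2 | intermediate
12 | (2R,3S)-3,5-bis(benzyloxy)-2-[4-(benzyloxy)-3-(methoxymethoxy)phenyl]-7-(methoxymethoxy)chromane | COCOc1cc(OCc3ccccc3)c2c(c1)O[C@H](c1ccc(OCc3ccccc3)c(OCOC)c1)[C@@H](OCc1ccccc1)C2 | intermediate
13 | (2R,3S)-3,5-bis(benzyloxy)-2-[4-(benzyloxy)-3-hydroxyphenyl]chroman-7-ol | Oc1cc(OCc3ccccc3)c2c(c1)O[C@H](c1ccc(OCc3ccccc3)c(O)c1)[C@@H](OCc1ccccc1)C2 | intermediate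
14 | 3,4,5-tris(benzyloxy)benzoic acid | OC(=O)c1cc(OCc2ccccc2)c(OCc2ccccc2)c(OCc2ccccc2)c1 | starting material
15 | (2R,3S)-3,5-bis(benzyloxy)-2-[4-(benzyloxy)-3-[3,4,5-tris(benzyloxy)benzoyloxy]phenyl]chroman-7-yl 3,4,5-tris(benzyloxy)benzoate | O=C(Oc1cc(OCc3ccccc3)c2c(c1)O[C@H](c1ccc(OCc3ccccc3)c(OC(=O)c3cc(OCc4ccccc4)c(OCc4ccccc4)c(OCc4ccccc4)c3)c1)[C@@H](OCc1ccccc1)C2)c1cc(OCc2ccccc2)c(OCc2ccccc2)c(OCc2ccccc2)c1 | intermediate
16 | catechin 7,3'-di-O-gallate, (2R,3S)-3,5-dihydroxy-2-[4-hydroxy-3-(3,4,5-trihydroxybenzoyloxy)phenyl]chroman-7-yl 3,4,5-trihydroxybenzoate | O=C(Oc1cc(O)c2c(c1)O[C@H](c1ccc(O)c(OC(=O)c3cc(O)c(O)c(O)c3)c1)[C@@H](O)C2)c1cc(O)c(O)c(O)c1 | target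

Total step count: 12. Longest linear sequence: 9 steps (steps 1, 2, 3, 7, 8, 9, 10, 11, 12; the branch from 5 through steps 4, 5, 6 is equally long).

Steps most likely to fail

Step 7 (Proposed new method). Several processes could defeat it:
- Weak discrimination between the two alkene faces, because the quinone methide terminus is an unsubstituted CH2 and all induction must be relayed to the dienophile.
- Friedel–Crafts self-condensation of the quinone methide with the electron-rich A rings present.
- Transfer of the styryl group from boron with loss of the placeholder.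
- Acid-induced loss of a MOM group.

The fallback sets out from 3 and 8 and returns at 10. The pinacol ester of 8 is cleaved with NaIO4/NH4OAc in aqueous acetone to [(E)-2-[4-(benzyloxy)-3-(methoxymethoxy)phenyl]ethenyl]boronic acid F1. F1 and salicylaldehyde 3 are then heated with catalytic dibenzylamine in dioxane, a known Petasis-type chromene synthesis (iminium alkenylation, loss of the amine, 6π-electrocyclisation), which should give racemic 5-(benzyloxy)-2-[4-(benzyloxy)-3-(methoxymethoxy)phenyl]-7-(methoxymethoxy)-2H-chromene F2. Copper-catalysed enantioselective hydroboration of F2 (CuCl, chiral bisphosphine, NaOtBu, B2pin2, MeOH, THF), run as a kinetic resolution, should place boron on C3 anti to the C2 aryl group. It should deliver 10 from the fast-reacting enantiomer, at the price of at most half of the material.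

Step 8. In the boron ate complex the C3–B bond lies antiperiplanar to the C2–O1 bond, so base-induced β-elimination with opening of ring C could compete with the migration to oxygen. The fallback sets out from 10 and returns at 11. KHF2 in MeOH/H2O converts 10 into potassium trifluoro[(2S,3S)-5-(benzyloxy)-2-[4-(benzyloxy)-3-(methoxymethoxy)phenyl]-7-(methoxymethoxy)chroman-3-yl]borate F3. Oxone in acetone/water should then oxidise F3 within minutes, without added base and with retention, to 11.

Step 1. Incomplete regiocontrol and over-alkylation may occur in the mono-protection of a triol. The fallback sets out from 1 and returns at 3, taking three steps in place of steps 1 and 2. MOMCl (2.2 equiv) and iPr2NEt give 2-hydroxy-4,6-bis(methoxymethoxy)benzaldehyde F4, in which only the chelated hydroxyl is left. BnBr/K2CO3 in warm DMF gives 2-(benzyloxy)-4,6-bis(methoxymethoxy)benzaldehyde F5. Brief treatment with dilute HCl in MeOH at 0 °C should then remove first the MOM group ortho to the formyl group, whose cleavage is assisted by the carbonyl and gives a hydrogen-bonded phenol, to give 3.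

Further compounds
F1 | step 7 | [(E)-2-[4-(benzyloxy)-3-(methoxymethoxy)phenyl]ethenyl]boronic acid | COCOc1cc(/C=C/B(O)O)ccc1OCc1ccccc1
F2 | step 7 | (±)-5-(benzyloxy)-2-[4-(benzyloxy)-3-(methoxymethoxy)phenyl]-7-(methoxymethoxy)-2H-chromene | COCOc1cc(OCc3ccccc3)c2C=CC(c3ccc(OCc4ccccc4)c(OCOC)c3)Oc2c1
F3 | step 8 | potassium trifluoro[(2S,3S)-5-(benzyloxy)-2-[4-(benzyloxy)-3-(methoxymethoxy)phenyl]-7-(methoxymethoxy)chroman-3-yl]borate | COCOc1cc(OCc3ccccc3)c2c(c1)O[C@H](c1ccc(OCc3ccccc3)c(OCOC)c1)[C@@H]([B-](F)(F)F)C2.[K+]
F4 | step 1 | 2-hydroxy-4,6-bis(methoxymethoxy)benzaldehyde | O=Cc1c(O)cc(OCOC)cc1OCOC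
F5 | step 1 | 2-(benzyloxy)-4,6-bis(methoxymethoxy)benzaldehyde | O=Cc1c(OCc2ccccc2)cc(OCOC)cc1OCOC
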